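The route rests on removing the propionate unit (lactone O, C16, C15, C17; cembrane numbering) from the carbocycle by cutting O–C3 and C1–C15. The feature exploited is the six-membered lactone ring O–C3–C2–C1–C15–C16. It bridges C1 and C3 of the 14-membered ring and has the tertiary C4 hydroxyl anti to O–C3, the imprint of a carboxylate that has opened a C3–C4 epoxide. The precursor 12 is acyclic: a farnesol-derived bis-epoxide ending in a (Z)-allylic propionate. In one flask an Ireland–Claisen rearrangement forges C1–C15, and the carboxylate it releases opens the epoxide at C3, fixing C1, C15, C3 and C4. Ring-closing metathesis, diimide reduction and a Schenck ene reaction complete the target.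

Key step: step 9

Remark on numbering: cembrane numbering of the target is used for every compound.
- C1 = ring CH bearing C15; C2 = lactone CH2; C3 = CH–O(lactone); C4 = C(C18H3)(OH).
- C7 = CH–OOH; C8 = C(=C19H2); C11/C12 = epoxide, with C12 bearing C20H3.
- C15 = CH(C17H3); C16 = lactone C=O.
- C13' is the carbinol carbon of 4, which leaves as part of propene in step 10.

Carbon provenance: farnesol supplies C2–C13 and C18–C20, compound 4 supplies C1 and C14, and propionic anhydride supplies C15–C17.

Assumptions: the C13=C14 alkene of 18 is drawn E, and either geometry gives 19. The C7 configuration in step 12 is assumed to follow from attack on the outer face of the ring alkene.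

Step 1
Reactants: 1 (2E,6E)-farnesol
Product: 2 (2S,3S)-2,3-epoxyfarnesol
Conditions: Ti(OiPr)4 (cat.), L-(+)-diethyl tartrate (cat.), t-BuOOH, 4 Å MS, CH2Cl2, −20 °C
Reagents that add atoms: tert-butyl hydroperoxide, CC(C)(C)OO
Why: Sharpless asymmetric epoxidation, in which only the allylic-alcohol alkene binds to the titanium tartrate and L-(+)-DET delivers oxygen to the face that gives the (3S,4S)-epoxide, fixing C4 for good and C3 for a later inversion.

Step 2
Reactants: 2 (2S,3S)-2,3-epoxyfarnesol
Product: 3 epoxyfarnesyl triflate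
Conditions: Tf2O, 2,6-lutidine, CH2Cl2, −78 °C; short cold work-up, used crude
Reagents that add atoms: triflic anhydride, O=S(=O)(OS(=O)(=O)C(F)(F)F)C(F)(F)F
Why: O-sulfonylation of a primary alcohol with a hindered base at low temperature leaves the epoxide and both alkenes untouched and gives a leaving group that can be displaced at −78 °C.

Step 3
Reactants: 3 epoxyfarnesyl triflate; 4 (S)-but-3-yn-2-ol
Product: 7 propargylic propionate, via dilithio butynolate 5 (not isolated), via lithium alkoxide 6 (not isolated)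
Conditions: 4, n-BuLi (2 equiv per 4), THF–DMPU, −78 → 0 °C; 3, −78 → −20 °C; then (EtCO)2O, 0 °C
Reagents that add atoms: propionic anhydride, CCC(=O)OC(=O)CC
Why: SN2 alkylation of a lithium acetylide by a primary triflate makes C1–C2 (the acetylide carbon of 5 outruns its alkoxide, and the triflate outruns the trisubstituted epoxide), the remaining alkoxide 6 is then O-acylated in the same flask, and the C13' stereocentre comes unchanged from 4.

Step 4
Reactants: 7 propargylic propionate
Product: 8 (Z)-allylic propionate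
Conditions: H2 (1 atm), Pd/CaCO3 poisoned with Pb(OAc)2, quinoline, EtOAc, 23 °C
Reagents that add atoms: none
Why: Lindlar semihydrogenation adds hydrogen syn to the alkyne and stops at the Z alkene, while the trisubstituted alkenes, the epoxide and the ester are inert.

Step 5
Reactants: 8 (Z)-allylic propionate
Product: 9 C13 allylic alcohol
Conditions: SeO2 (cat.), t-BuOOH, CH2Cl2, 0 °C
Reagents that add atoms: tert-butyl hydroperoxide, CC(C)(C)OO (oxygen relayed through SeO2, O=[Se]=O)
Why: Catalytic SeO2 allylic oxidation (ene reaction, then [2,3] shift) is E-selective and should prefer the terminal gem-dimethyl alkene over the internal C7=C8 alkene and the acyloxy-deactivated disubstituted alkene.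

Step 6
Reactants: 9 C13 allylic alcohol
Product: 10 bis-epoxy alcohol
Conditions: Ti(OiPr)4 (cat.), L-(+)-diethyl tartrate (cat.), t-BuOOH, 4 Å MS, CH2Cl2, −20 °C
Reagents that add atoms: tert-butyl hydroperoxide, CC(C)(C)OO
Why: A second Sharpless asymmetric epoxidation, in which only the C11=C12 alkene of the new allylic alcohol is activated and L-(+)-DET again gives the (S,S)-epoxide (11S,12S), leaving C7=C8 and the Z alkene untouched.

Step 7
Reactants: 10 bis-epoxy alcohol
Product: 11 bis-epoxy aldehyde
Conditions: TEMPO (cat.), PhI(OAc)2, CH2Cl2, 23 °C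
Reagents that add atoms: none
Why: Oxoammonium (TEMPO) oxidation of a primary alcohol stops at the aldehyde under almost neutral conditions, and the α-carbon C12 is quaternary, so nothing can epimerise.

Step 8
Reactants: 11 bis-epoxy aldehyde
Product: 12 vinyl-epoxide propionate
Conditions: Ph3PCH3Br, NaN(SiMe3)2, THF, −78 → 0 °C
Reagents that add atoms: methyltriphenylphosphonium bromide, C[P+](c1ccccc1)(c1ccccc1)c1ccccc1.[Br-]
Why: Wittig methylenation, in which the non-stabilised ylide adds to the aldehyde far faster than to the secondary propionate at low temperature and does not touch the epoxides.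

Step 9
Reactants: 12 vinyl-epoxide propionate
Product: 17 hydroxy δ-lactone, via lithium enolate 13 (not isolated), via silyl ketene acetal 14 (not isolated), via silyl ester 15 (not isolated), via ammonium carboxylate 16 (not isolated)
Conditions: LiN(iPr)2, THF–DMPU (3:1), −78 °C; t-BuMe2SiCl, −78 → 23 °C, then 40 °C; then Bu4NF (THF, wet), 40 °C; pH 7 buffer
Reagents that add atoms: none
Why: LiN(iPr)2 in THF–DMPU gives enolate 13 with methyl cis to OLi, t-BuMe2SiCl traps it as the (Z)-silyl ketene acetal 14, and 14 undergoes the Ireland–Claisen [3,3] shift through a chair with the C13' methyl equatorial, making C1–C15, an (E)-propenyl group and silyl ester 15. Fluoride then frees carboxylate 16, whose oxygen attacks C3 of the neighbouring (3S,4S)-epoxide from the rear to form O–C3; this is the known lactonisation of 5,6-epoxy acids, and the δ-lactone ring closes 6-exo-tet. C1 is set by suprafacial 1,3-chirality transfer from the (S)-carbinol C13' across the Z alkene (allylic strain excludes the chair with an axial methyl), C15 by the ketene acetal geometry, C3 by inversion and C4 by retention of the step 1 epoxide. The step needs attack at C3 rather than C4 (7-endo) and on the C3–C4 rather than the C11–C12 epoxide. Basic conditions free of Lewis acid send the carboxylate to the less substituted carbon, and only the C3–C4 epoxide lies within reach of a six-membered transition state, while the acid-sensitive vinyl epoxide is spared. All three substituents on the lactone ring of 17 are equatorial, so the kinetic product is also the thermodynamic one.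

Step 10
Reactants: 17 hydroxy δ-lactone
Product: 18 macrocyclic 7,13-diene
Conditions: second-generation Grubbs catalyst RuCl2(=CHPh)(PCy3)(H2IMes) (10 mol %), CH2Cl2, high dilution, 40 °C
Reagents that add atoms: none
Why: Ring-closing metathesis of the vinyl epoxide and the propenyl group closes the 14-membered ring at C13=C14 with loss of propene. C7=C8 is too hindered to compete, and a six-membered closure from C13 to C8 is excluded by the trans epoxide in that tether.

Step 11
Reactants: 18 macrocyclic 7,13-diene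
Product: 19 macrocyclic 7-ene
Conditions: 2-nitrobenzenesulfonohydrazide (excess), Et3N, CH2Cl2, 23 °C
Reagents that add atoms: none
Why: Diimide reduction (concerted syn transfer of two hydrogens) discriminates by substitution, so the 1,2-disubstituted C13=C14 alkene should go before the trisubstituted C7=C8, and the allylic epoxide is not hydrogenolysed as it could be over palladium.

Step 12
Reactants: 19 macrocyclic 7-ene
Product: 20 CNP0319766.1
Conditions: O2, tetraphenylporphyrin (cat.), visible light, CH2Cl2, −20 °C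
Reagents that add atoms: oxygen, O=O
Why: Schenck ene reaction on the only remaining alkene, in which singlet oxygen takes hydrogen from the more crowded C6/C19 side of the E alkene; abstraction from the freely rotating C19 methyl places OOH on C7 and the alkene at C8=C19, and 7R should follow from attack on the outer face of the alkene, which stands perpendicular to the mean plane of the 14-membered ring.

Compound list
1 | (2E,6E)-farnesol, (2E,6E)-3,7,11-trimethyldodeca-2,6,10-trien-1-ol | CC(C)=CCC/C(C)=C/CC/C(C)=C/CO | starting material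
2 | (2S,3S)-2,3-epoxyfarnesol, [(2S,3S)-3-[(3E)-4,8-dimethylnona-3,7-dienyl]-3-methyloxiran-2-yl]methanol | CC(C)=CCC/C(C)=C/CC[C@]1(C)O[C@H]1CO | intermediate
3 | [(2S,3S)-3-[(3E)-4,8-dimethylnona-3,7-dienyl]-3-methyloxiran-2-yl]methyl trifluoromethanesulfonate | CC(C)=CCC/C(C)=C/CC[C@]1(C)O[C@H]1COS(=O)(=O)C(F)(F)F | intermediate
4 | (S)-but-3-yn-2-ol | C[C@H](O)C#C | starting material
5 | O,C-dilithio derivative of (S)-but-3-yn-2-ol | C[C@H]([O-])C#[C-].[Li+].[Li+] | intermediate
6 | lithium (2S)-5-[(2S,3S)-3-[(3E)-4,8-dimethylnona-3,7-dienyl]-3-methyloxiran-2-yl]pent-3-yn-2-olate | CC(C)=CCC/C(C)=C/CC[C@]1(C)O[C@H]1CC#C[C@H](C)[O-].[Li+] | intermediate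
7 | (2S)-5-[(2S,3S)-3-[(3E)-4,8-dimethylnona-3,7-dienyl]-3-methyloxiran-2-yl]pent-3-yn-2-yl propanoate | CC(C)=CCC/C(C)=C/CC[C@]1(C)O[C@H]1CC#C[C@H](C)OC(=O)CC | intermediate
8 | (2S,3Z)-5-[(2S,3S)-3-[(3E)-4,8-dimethylnona-3,7-dienyl]-3-methyloxiran-2-yl]pent-3-en-2-yl propanoate | CC(C)=CCC/C(C)=C/CC[C@]1(C)O[C@H]1C/C=C\[C@H](C)OC(=O)CC | intermediate
9 | (2S,3Z)-5-[(2S,3S)-3-[(3E,7E)-9-hydroxy-4,8-dimethylnona-3,7-dienyl]-3-methyloxiran-2-yl]pent-3-en-2-yl propanoate | OC/C(C)=C/CC/C(C)=C/CC[C@]1(C)O[C@H]1C/C=C\[C@H](C)OC(=O)CC | intermediate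
10 | (2S,3Z)-5-[(2S,3S)-3-[(3E)-6-[(2S,3S)-3-(hydroxymethyl)-3-methyloxiran-2-yl]-4-methylhex-3-enyl]-3-methyloxiran-2-yl]pent-3-en-2-yl propanoate | OC[C@]1(C)O[C@H]1CC/C(C)=C/CC[C@]2(C)O[C@H]2C/C=C\[C@H](C)OC(=O)CC | intermediate
11 | (2S,3Z)-5-[(2S,3S)-3-[(3E)-6-[(2S,3R)-3-formyl-3-methyloxiran-2-yl]-4-methylhex-3-enyl]-3-methyloxiran-2-yl]pent-3-en-2-yl propanoate | O=C[C@]1(C)O[C@H]1CC/C(C)=C/CC[C@]2(C)O[C@H]2C/C=C\[C@H](C)OC(=O)CC | intermediate
12 | (2S,3Z)-5-[(2S,3S)-3-[(3E)-6-[(2S,3S)-3-ethenyl-3-methyloxiran-2-yl]-4-methylhex-3-enyl]-3-methyloxiran-2-yl]pent-3-en-2-yl propanoate | C=C[C@]1(C)O[C@H]1CC/C(C)=C/CC[C@]2(C)O[C@H]2C/C=C\[C@H](C)OC(=O)CC | intermediate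
13 | lithium enolate of 12, C17 methyl cis to OLi | C=C[C@]1(C)O[C@H]1CC/C(C)=C/CC[C@]2(C)O[C@H]2C/C=C\[C@H](C)O/C([O-])=C/C.[Li+] | intermediate
14 | (Z)-tert-butyldimethylsilyl ketene acetal of 12, C17 methyl cis to OSi | C=C[C@]1(C)O[C@H]1CC/C(C)=C/CC[C@]2(C)O[C@H]2C/C=C\[C@H](C)O/C(O[Si](C)(C)C(C)(C)C)=C/C | intermediate
15 | tert-butyldimethylsilyl ester of the (1S,15S)-anti Claisen acid, with (E)-propenyl on C1 and both epoxides intact | C=C[C@]1(C)O[C@H]1CC/C(C)=C/CC[C@]2(C)O[C@H]2C[C@@H](/C=C/C)[C@H](C)C(=O)O[Si](C)(C)C(C)(C)C | intermediate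
16 | tetrabutylammonium salt of the same (1S,15S)-5,6-epoxy acid | C=C[C@]1(C)O[C@H]1CC/C(C)=C/CC[C@]2(C)O[C@H]2C[C@@H](/C=C/C)[C@H](C)C(=O)[O-].CCCC[N+](CCCC)(CCCC)CCCC | intermediate
17 | (3S,4S,6R)-6-[(2S,5E)-8-[(2S,3S)-3-ethenyl-3-methyloxiran-2-yl]-2-hydroxy-6-methyloct-5-en-2-yl]-3-methyl-4-[(1E)-prop-1-enyl]oxan-2-one | C=C[C@]1(C)O[C@H]1CC/C(C)=C/CC[C@](C)(O)[C@H]1C[C@@H](/C=C/C)[C@H](C)C(=O)O1 | intermediate
18 | (1S,3R,4S,7E,11S,12S,13E,15S)-11,12-epoxy-4-hydroxycembra-7,13-dien-16,3-olide | C/C1=C\CC[C@](C)(O)[C@H]2C[C@@H](/C=C/[C@]3(C)O[C@H]3CC1)[C@H](C)C(=O)O2 | intermediate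
19 | (1R,3R,4S,7E,11S,12S,15S)-11,12-epoxy-4-hydroxycembr-7-en-16,3-olide | C/C1=C\CC[C@](C)(O)[C@H]2C[C@@H](CC[C@]3(C)O[C@H]3CC1)[C@H](C)C(=O)O2 | intermediate
20 | CNP0319766.1, (1R,3R,4S,7R,11S,12S,15S)-11,12-epoxy-7-hydroperoxy-4-hydroxycembr-8(19)-en-16,3-olide | C=C1CC[C@@H]2O[C@@]2(C)CC[C@@H]2C[C@@H](OC(=O)[C@H]2C)[C@@](C)(O)CC[C@H]1OO | target

Total step count: 12. Longest linear sequence: 12 steps (1 → 20).

Steps most likely to fail

Step 9. Leakage in the enolate geometry or a competing boat transition state would erode control at C15. C1 is not at risk, because chair and boat both use the allyl face dictated by C13'. The fallback replaces kinetic control at C15 by thermodynamic control. It sets out from 12 and comes back at 17. The cascade is run as described, and the crude mixture of 17 and the C15-epimeric lactone F1 is treated with DBU in toluene. Reversible enolisation of the lactone should funnel the axial-methyl epimer into the all-equatorial 17.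

Step 10. The ruthenium alkylidene may fail to form at, or to engage, the alkene next to quaternary C12, so that oligomerisation through the propenyl ends or catalyst decay takes over. The fallback is a relay design that changes the substrate. It sets out from 11 and comes back at 18.
- Wittig reaction of 11 with the ylide from hex-5-enyltriphenylphosphonium bromide gives the relay ester F2.
- The cascade of step 9 then runs through the lithium enolate F3, the silyl ketene acetal F4, the silyl ester F5 and the ammonium carboxylate F6 to the relay lactone F7.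
- The catalyst loads on the unhindered terminal alkene of F7, expels cyclopentene and is thereby placed on C13. From there it closes onto the propenyl group to give 18.

Step 12. Poor facial selectivity at C7 is possible through attack on a second ring conformer, alongside competing hydrogen abstraction from C6. The fallback makes the C7–O bond by substitution instead of by the ene reaction. It sets out from 19 and comes back at 20.
- If oxygen arrives from the wrong face, the 7-epi-hydroperoxide F8 is separated and reduced with PPh3 to the (7S)-allylic alcohol F9.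
- The secondary hydroxyl is converted selectively with MsCl and Et3N at low temperature into the (7S)-mesylate F10.
- Displacement with anhydrous ethereal H2O2 at low temperature, a known route to allylic hydroperoxides, should give 20 with inversion.

Further compounds
F1 | step 9 | (3R,4S,6R)-6-[(2S,5E)-8-[(2S,3S)-3-ethenyl-3-methyloxiran-2-yl]-2-hydroxy-6-methyloct-5-en-2-yl]-3-methyl-4-[(1E)-prop-1-enyl]oxan-2-one (15-epi-17) | C=C[C@]1(C)O[C@H]1CC/C(C)=C/CC[C@](C)(O)[C@H]1C[C@@H](/C=C/C)[C@@H](C)C(=O)O1
F2 | step 10 | relay ester, 12 with (1Z)-hepta-1,6-dienyl in place of ethenyl on C12 | C=CCCC/C=C\[C@]1(C)O[C@H]1CC/C(C)=C/CC[C@]2(C)O[C@H]2C/C=C\[C@H](C)OC(=O)CC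
F3 | step 10 | lithium enolate of F2, methyl cis to OLi | C=CCCC/C=C\[C@]1(C)O[C@H]1CC/C(C)=C/CC[C@]2(C)O[C@H]2C/C=C\[C@H](C)O/C([O-])=C/C.[Li+]
F4 | step 10 | (Z)-tert-butyldimethylsilyl ketene acetal of F2 | C=CCCC/C=C\[C@]1(C)O[C@H]1CC/C(C)=C/CC[C@]2(C)O[C@H]2C/C=C\[C@H](C)O/C(O[Si](C)(C)C(C)(C)C)=C/C
F5 | step 10 | tert-butyldimethylsilyl ester of the relay Claisen acid | C=CCCC/C=C\[C@]1(C)O[C@H]1CC/C(C)=C/CC[C@]2(C)O[C@H]2C[C@@H](/C=C/C)[C@H](C)C(=O)O[Si](C)(C)C(C)(C)C
F6 | step 10 | tetrabutylammonium salt of the relay Claisen acid | C=CCCC/C=C\[C@]1(C)O[C@H]1CC/C(C)=C/CC[C@]2(C)O[C@H]2C[C@@H](/C=C/C)[C@H](C)C(=O)[O-].CCCC[N+](CCCC)(CCCC)CCCC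
F7 | step 10 | relay lactone, 17 with (1Z)-hepta-1,6-dienyl in place of ethenyl on C12 | C=CCCC/C=C\[C@]1(C)O[C@H]1CC/C(C)=C/CC[C@](C)(O)[C@H]1C[C@@H](/C=C/C)[C@H](C)C(=O)O1
F8 | step 12 | (7S)-hydroperoxide, 7-epi-20 | C=C1CC[C@@H]2O[C@@]2(C)CC[C@@H]2C[C@@H](OC(=O)[C@H]2C)[C@@](C)(O)CC[C@@H]1OO
F9 | step 12 | (1R,3R,4S,7S,11S,12S,15S)-11,12-epoxy-4,7-dihydroxycembr-8(19)-en-16,3-olide | C=C1CC[C@@H]2O[C@@]2(C)CC[C@@H]2C[C@@H](OC(=O)[C@H]2C)[C@@](C)(O)CC[C@@H]1O
F10 | step 12 | 7-O-methanesulfonate of F9 | C=C1CC[C@@H]2O[C@@]2(C)CC[C@@H]2C[C@@H](OC(=O)[C@H]2C)[C@@](C)(O)CC[C@@H]1OS(C)(=O)=O
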